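**Plan**

- Retrosynthesis: the five benzyl ethers are removed first; the flavonol is then cut at its pyranone ring (O1–C2 and C2–C3 of the chromone) back to an aryl aldehyde on benzofuran C4, itself from C4–Br, and a phloroacetophenone; last, ring D is cut at C2–C3 and O1–C2.
- Enabling feature (benzofuran numbering): O1 and the benzylic carbon C3 sit on the adjacent ring B carbons C7a and C3a, so they are the two ends of an o-quinone methide (O=C7a–C3a=C3). The one carbon between them, C2, is a guaiacyl-CH (benzylidene) unit.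
- Forward: a ring B sulfone (from 2,3-dihydroxybenzaldehyde) and a guaiacylmethyl thiolanium salt are joined in a [4+1] annulation that closes ring D. Then C4–Br → CHO → chalcone → chromone ring → 3-hydroxylation → global debenzylation.
- Stereochemistry: C2 comes from the twofold-symmetric (2R,5R)-2,5-dimethylthiolane (from (2S,5S)-hexane-2,5-diol by double inversion). C3 is set trans to C2 in the same step (betaine formation, then invertive closure). No later step touches either centre.

Key step: step 11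

Assumption: the ylide of the (2R,5R)-thiolane is taken to react on the same face as in its benzylidene transfer to aldehydes, which after the invertive ring closure corresponds to 2R; (2R,3S) refers to benzofuran numbering.

**Route**

Step 1
Reactants: 1 2,3-dihydroxybenzaldehyde
Product: 2 3-(benzyloxy)-2-hydroxybenzaldehyde
Conditions: NaH (2.2 equiv), DMSO, rt; BnBr (1.0 equiv), rt; aq. HCl
Reagents that add atoms: benzyl bromide BrCc1ccccc1
Why: Williamson etherification of the dianion, in which the 2-oxide is tied up by conjugation and chelation with the formyl group so that the more nucleophilic 3-oxide takes the single equivalent of benzyl bromide.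

Step 2
Reactants: 2 3-(benzyloxy)-2-hydroxybenzaldehyde
Product: 3 2-(benzyloxy)-6-formylphenyl acetate
Conditions: Ac2O, pyridine, DMAP (cat.), CH2Cl2, 0 °C to rt
Reagents that add atoms: acetic anhydride CC(=O)OC(C)=O
Why: Nucleophile-catalysed O-acylation of the phenol, which turns the strongest ring donor into a weak one so that the benzyloxy group directs the next step.

Step 3
Reactants: 3 2-(benzyloxy)-6-formylphenyl acetate
Product: 4 6-(benzyloxy)-3-bromo-2-formylphenyl acetate
Conditions: Br2 (1.05 equiv), NaOAc, AcOH, rt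
Reagents that add atoms: bromine BrBr
Why: Electrophilic aromatic bromination should go para to the benzyloxy group (C6 of the benzaldehyde), the most activated open position once the phenol is acetylated, as is known for the acetate of o-vanillin.

Step 4
Reactants: 4 6-(benzyloxy)-3-bromo-2-formylphenyl acetate
Product: 5 3-(benzyloxy)-6-bromo-2-hydroxybenzaldehyde
Conditions: K2CO3 (1.1 equiv), MeOH, 0 °C to rt; aq. HCl
Reagents that add atoms: none
Why: Base-mediated methanolysis (transesterification) of the aryl acetate, which is far more labile than the benzyl ether, the aryl bromide or the aldehyde.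

Step 5
Reactants: 5 3-(benzyloxy)-6-bromo-2-hydroxybenzaldehyde
Product: 6 6-(benzyloxy)-2-[2-(benzyloxy)-1-hydroxyethyl]-3-bromophenol (racemic)
Conditions: NaH (1.05 equiv), THF, 0 °C; then BnOCH2Li [from BnOCH2SnBu3 (1.3 equiv), n-BuLi (1.25 equiv), THF, −78 °C], −78 °C; aq. NH4Cl
Reagents that add atoms: tributyl[(benzyloxy)methyl]stannane CCCC[Sn](CCCC)(CCCC)COCc1ccccc1
Why: 1,2-Addition of an α-alkoxymethyllithium (made by tin–lithium exchange) to the aldehyde of the pre-formed sodium phenoxide should outrun bromine–lithium exchange at −78 °C, and the racemic carbinol centre is immaterial because it is destroyed at the quinone methide stage.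

Step 6
Reactants: 6 6-(benzyloxy)-2-[2-(benzyloxy)-1-hydroxyethyl]-3-bromophenol
Product: 7 6-(benzyloxy)-2-[2-(benzyloxy)-1-(phenylsulfonyl)ethyl]-3-bromophenol (racemic)
Conditions: PhSO2Na (3 equiv), HCO2H, CH2Cl2, rt to 40 °C
Reagents that add atoms: sodium benzenesulfinate [Na+].[O-]S(=O)c1ccccc1
Why: Acid-promoted SN1 substitution of the o-hydroxybenzylic alcohol through the protonated o-quinone methide, captured at sulfur by the soft sulfinate, is the standard preparation of 2-(1-sulfonylalkyl)phenols; the centre is racemic and later destroyed.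

Step 7
Reactants: 8 (2S,5S)-hexane-2,5-diol
Product: 9 (2S,5S)-hexane-2,5-diyl dimethanesulfonate
Conditions: MsCl (2.4 equiv), Et3N, CH2Cl2, 0 °C
Reagents that add atoms: methanesulfonyl chloride CS(=O)(=O)Cl
Why: O-Sulfonylation proceeds with retention because no bond to either stereocentre is broken.

Step 8
Reactants: 9 (2S,5S)-hexane-2,5-diyl dimethanesulfonate
Product: 10 (2R,5R)-2,5-dimethylthiolane
Conditions: Na2S·9H2O, DMSO, rt
Reagents that add atoms: sodium sulfide [Na+].[Na+].[S-2]
Why: Double SN2 displacement by sulfide (intermolecular, then 5-exo-tet) inverts both centres, so the (2S,5S)-dimesylate should give the (2R,5R)-thiolane.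

Step 9
Reactants: 11 [4-(benzyloxy)-3-methoxyphenyl]methanol
Product: 12 1-(benzyloxy)-4-(bromomethyl)-2-methoxybenzene
Conditions: PBr3 (0.4 equiv), Et2O, 0 °C
Reagents that add atoms: phosphorus tribromide BrP(Br)Br
Why: Standard conversion of an electron-rich benzylic alcohol into the bromide by bromide displacement on the phosphite ester at low temperature.

Step 10
Reactants: 10 (2R,5R)-2,5-dimethylthiolane; 12 1-(benzyloxy)-4-(bromomethyl)-2-methoxybenzene
Product: 13 (2R,5R)-1-[4-(benzyloxy)-3-methoxybenzyl]-2,5-dimethylthiolan-1-ium tetrafluoroborate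
Conditions: AgBF4 (1.0 equiv), CH2Cl2, 0 °C to rt, dark
Reagents that add atoms: silver tetrafluoroborate [Ag+].F[B-](F)(F)F
Why: S-Alkylation of the sulfide by the benzylic bromide is driven by AgBr precipitation and gives a bromide-free salt, and the twofold axis makes both sulfur lone pairs equivalent so that only one sulfonium salt can form.

Step 11
Reactants: 7 6-(benzyloxy)-2-[2-(benzyloxy)-1-(phenylsulfonyl)ethyl]-3-bromophenol; 13 (2R,5R)-1-[4-(benzyloxy)-3-methoxybenzyl]-2,5-dimethylthiolan-1-ium tetrafluoroborate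
Product: 17 (2R,3S)-7-(benzyloxy)-3-[(benzyloxy)methyl]-2-[4-(benzyloxy)-3-methoxyphenyl]-4-bromo-2,3-dihydro-1-benzofuran, via o-quinone methide 14 (not isolated), via sulfonium ylide 15 (not isolated), via betaine 16 (not isolated)
Conditions: 13 (1.5 equiv), Cs2CO3 (3 equiv), MeCN/CH2Cl2, −20 °C to rt
Reagents that add atoms: none
Why: Cs2CO3 turns 7 into its phenoxide, which expels benzenesulfinate to give o-quinone methide 14 (C7a=O, C3a=C3), and deprotonates 13 to ylide 15; the ylide carbon adds to the exocyclic C3 in a conjugate addition that rearomatises ring B and gives betaine 16, whose phenoxide O1 then displaces the thiolane from C2. The closest known reaction type is the base-mediated formal [4+1] annulation of in situ o-quinone methides from 2-(1-sulfonylalkyl)phenols with sulfonium ylides to trans-2,3-dihydrobenzofurans, combined with asymmetric benzylidene transfer from twofold-symmetric 2,5-dimethylthiolanium ylides. Ring D closes by a 5-exo-tet SN2 displacement with inversion at C2. C2 is controlled by the (2R,5R)-thiolane, whose methyl groups leave one face of the ylide carbon open, together with the invertive closure; C3 is set relative to C2 in the C–C bond formation, where the betaine with guaiacyl and CH2OBn anti is favoured and closes to the trans (2R,3S) ring. The step needs C–C bond formation at the methide carbon in preference to O-benzylation of the phenoxide by 13 or tautomerisation of 14 to an enol ether, and high face selectivity at the ylide; it relies on fast sulfinate loss from the phenoxide, the high electrophilicity of the methide carbon, slow release of both partners by the insoluble carbonate at low temperature, and the rigid sulfide.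

Step 12
Reactants: 17 (2R,3S)-7-(benzyloxy)-3-[(benzyloxy)methyl]-2-[4-(benzyloxy)-3-methoxyphenyl]-4-bromo-2,3-dihydro-1-benzofuran
Product: 19 (2R,3S)-7-(benzyloxy)-3-[(benzyloxy)methyl]-2-[4-(benzyloxy)-3-methoxyphenyl]-2,3-dihydro-1-benzofuran-4-carbaldehyde, via aryllithium 18 (not isolated)
Conditions: n-BuLi (1.1 equiv), THF, −78 °C; DMF, −78 to 0 °C; aq. NH4Cl
Reagents that add atoms: N,N-dimethylformamide CN(C)C=O
Why: Bromine–lithium exchange followed by formylation of the aryllithium with DMF (Bouveault-type) should be faster at −78 °C than any lithiation of the benzyl ethers, and neither stereocentre is acidic.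

Step 13
Reactants: 20 1-(2,4,6-trihydroxyphenyl)ethan-1-one
Product: 21 1-[2,4-bis(benzyloxy)-6-hydroxyphenyl]ethan-1-one
Conditions: BnBr (2.1 equiv), K2CO3 (2.2 equiv), DMF, rt to 60 °C
Reagents that add atoms: benzyl bromide BrCc1ccccc1
Why: Williamson etherification under carbonate leaves untouched the one hydroxyl that remains hydrogen-bonded to the acetyl carbonyl, the least nucleophilic of the three.

Step 14
Reactants: 19 (2R,3S)-7-(benzyloxy)-3-[(benzyloxy)methyl]-2-[4-(benzyloxy)-3-methoxyphenyl]-2,3-dihydro-1-benzofuran-4-carbaldehyde; 21 1-[2,4-bis(benzyloxy)-6-hydroxyphenyl]ethan-1-one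
Product: 22 (E)-1-[2,4-bis(benzyloxy)-6-hydroxyphenyl]-3-[(2R,3S)-7-(benzyloxy)-3-[(benzyloxy)methyl]-2-[4-(benzyloxy)-3-methoxyphenyl]-2,3-dihydro-1-benzofuran-4-yl]prop-2-en-1-one
Conditions: KOH (50% aq.), EtOH/THF, rt; aq. HCl
Reagents that add atoms: none
Why: Claisen–Schmidt condensation of the acetophenone enolate with the non-enolisable aldehyde and E1cB dehydration should give the E-enone, while C2–H and C3–H are not acidic enough to epimerise.

Step 15
Reactants: 22 (E)-1-[2,4-bis(benzyloxy)-6-hydroxyphenyl]-3-[(2R,3S)-7-(benzyloxy)-3-[(benzyloxy)methyl]-2-[4-(benzyloxy)-3-methoxyphenyl]-2,3-dihydro-1-benzofuran-4-yl]prop-2-en-1-one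
Product: 23 5,7-bis(benzyloxy)-2-[(2R,3S)-7-(benzyloxy)-3-[(benzyloxy)methyl]-2-[4-(benzyloxy)-3-methoxyphenyl]-2,3-dihydro-1-benzofuran-4-yl]-4H-chromen-4-one
Conditions: I2 (10 mol%), DMSO, 120 °C
Reagents that add atoms: none
Why: Iodine-catalysed oxidative cyclisation of a 2'-hydroxychalcone in DMSO (oxa-Michael closure and dehydrogenation with DMSO as terminal oxidant) is the standard flavone synthesis and tolerates aryl benzyl ethers when iodine is kept catalytic.

Step 16
Reactants: 23 5,7-bis(benzyloxy)-2-[(2R,3S)-7-(benzyloxy)-3-[(benzyloxy)methyl]-2-[4-(benzyloxy)-3-methoxyphenyl]-2,3-dihydro-1-benzofuran-4-yl]-4H-chromen-4-one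
Product: 25 5,7-bis(benzyloxy)-2-[(2R,3S)-7-(benzyloxy)-3-[(benzyloxy)methyl]-2-[4-(benzyloxy)-3-methoxyphenyl]-2,3-dihydro-1-benzofuran-4-yl]-3-hydroxy-4H-chromen-4-one, via flavone 2,3-epoxide 24 (not isolated)
Conditions: DMDO, acetone/CH2Cl2, 0 °C to rt; then TsOH·H2O (cat.), CH2Cl2, rt
Reagents that add atoms: dimethyldioxirane CC1(C)OO1
Why: Epoxidation of the chromone C2=C3 bond by neutral DMDO and acid-catalysed opening with tautomerisation to the 3-hydroxyflavone is the established two-stage C3 hydroxylation of 5,7-dialkoxyflavones, and the epoxide centres are lost again so their configuration does not matter.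

Step 17
Reactants: 25 5,7-bis(benzyloxy)-2-[(2R,3S)-7-(benzyloxy)-3-[(benzyloxy)methyl]-2-[4-(benzyloxy)-3-methoxyphenyl]-2,3-dihydro-1-benzofuran-4-yl]-3-hydroxy-4H-chromen-4-one
Product: 26 3,5,7-trihydroxy-2-[(2R,3S)-7-hydroxy-2-(4-hydroxy-3-methoxyphenyl)-3-(hydroxymethyl)-2,3-dihydro-1-benzofuran-4-yl]-4H-chromen-4-one (CNP0195987.1)
Conditions: H2 (1 atm), Pd/C (10 wt% Pd), THF/MeOH, rt
Reagents that add atoms: none
Why: Catalytic hydrogenolysis should remove the four aryl benzyl ethers and the alkyl benzyl ether under neutral conditions at low pressure, under which the flavonol double bond and the C2–O1 bond of the dihydrobenzofuran are expected to survive.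

**Compound list**

1 | 2,3-dihydroxybenzaldehyde | O=Cc1cccc(O)c1O | starting material
2 | 3-(benzyloxy)-2-hydroxybenzaldehyde | O=Cc1cccc(OCc2ccccc2)c1O | intermediate
3 | 2-(benzyloxy)-6-formylphenyl acetate | CC(=O)Oc1c(C=O)cccc1OCc1ccccc1 | intermediate
4 | 6-(benzyloxy)-3-bromo-2-formylphenyl acetate | CC(=O)Oc1c(C=O)c(Br)ccc1OCc1ccccc1 | intermediate
5 | 3-(benzyloxy)-6-bromo-2-hydroxybenzaldehyde | O=Cc1c(Br)ccc(OCc2ccccc2)c1O | intermediate
6 | 6-(benzyloxy)-2-[2-(benzyloxy)-1-hydroxyethyl]-3-bromophenol (racemic) | OC(COCc1ccccc1)c1c(Br)ccc(OCc2ccccc2)c1O | intermediate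
7 | 6-(benzyloxy)-2-[2-(benzyloxy)-1-(phenylsulfonyl)ethyl]-3-bromophenol (racemic) | Oc1c(OCc2ccccc2)ccc(Br)c1C(COCc1ccccc1)S(=O)(=O)c1ccccc1 | intermediate
8 | (2S,5S)-hexane-2,5-diol | C[C@H](O)CC[C@H](C)O | starting material
9 | (2S,5S)-hexane-2,5-diyl dimethanesulfonate | C[C@H](OS(C)(=O)=O)CC[C@H](C)OS(C)(=O)=O | intermediate
10 | (2R,5R)-2,5-dimethylthiolane | C[C@@H]1CC[C@@H](C)S1 | intermediate
11 | [4-(benzyloxy)-3-methoxyphenyl]methanol | COc1cc(CO)ccc1OCc1ccccc1 | starting material
12 | 1-(benzyloxy)-4-(bromomethyl)-2-methoxybenzene | COc1cc(CBr)ccc1OCc1ccccc1 | intermediate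
13 | (2R,5R)-1-[4-(benzyloxy)-3-methoxybenzyl]-2,5-dimethylthiolan-1-ium tetrafluoroborate | C[C@@H]1CC[C@@H](C)[S+]1Cc1ccc(OCc2ccccc2)c(OC)c1.F[B-](F)(F)F | intermediate
14 | 6-(benzyloxy)-2-[2-(benzyloxy)ethylidene]-3-bromocyclohexa-3,5-dien-1-one (o-quinone methide, alkene geometry not defined) | O=C1C(OCc2ccccc2)=CC=C(Br)C1=CCOCc1ccccc1 | intermediate
15 | [4-(benzyloxy)-3-methoxyphenyl][(2R,5R)-2,5-dimethylthiolan-1-ium-1-yl]methanide (sulfonium ylide) | C[C@@H]1CC[C@@H](C)[S+]1[CH-]c1ccc(OCc2ccccc2)c(OC)c1 | intermediate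
16 | 6-(benzyloxy)-2-{(1S,2S)-3-(benzyloxy)-1-[4-(benzyloxy)-3-methoxyphenyl]-1-[(2R,5R)-2,5-dimethylthiolan-1-ium-1-yl]propan-2-yl}-3-bromophenolate (betaine) | COc1cc([C@@H]([S+]2[C@H](C)CC[C@H]2C)[C@H](COCc2ccccc2)c2c(Br)ccc(OCc3ccccc3)c2[O-])ccc1OCc1ccccc1 | intermediate
17 | (2R,3S)-7-(benzyloxy)-3-[(benzyloxy)methyl]-2-[4-(benzyloxy)-3-methoxyphenyl]-4-bromo-2,3-dihydro-1-benzofuran | COc1cc([C@@H]2Oc3c(OCc4ccccc4)ccc(Br)c3[C@H]2COCc2ccccc2)ccc1OCc1ccccc1 | intermediate
18 | [(2R,3S)-7-(benzyloxy)-3-[(benzyloxy)methyl]-2-[4-(benzyloxy)-3-methoxyphenyl]-2,3-dihydro-1-benzofuran-4-yl]lithium | COc1cc([C@@H]2Oc3c(OCc4ccccc4)ccc([Li])c3[C@H]2COCc2ccccc2)ccc1OCc1ccccc1 | intermediate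
19 | (2R,3S)-7-(benzyloxy)-3-[(benzyloxy)methyl]-2-[4-(benzyloxy)-3-methoxyphenyl]-2,3-dihydro-1-benzofuran-4-carbaldehyde | COc1cc([C@@H]2Oc3c(OCc4ccccc4)ccc(C=O)c3[C@H]2COCc2ccccc2)ccc1OCc1ccccc1 | intermediate
20 | 1-(2,4,6-trihydroxyphenyl)ethan-1-one | CC(=O)c1c(O)cc(O)cc1O | starting material
21 | 1-[2,4-bis(benzyloxy)-6-hydroxyphenyl]ethan-1-one | CC(=O)c1c(O)cc(OCc2ccccc2)cc1OCc1ccccc1 | intermediate
22 | (E)-1-[2,4-bis(benzyloxy)-6-hydroxyphenyl]-3-[(2R,3S)-7-(benzyloxy)-3-[(benzyloxy)methyl]-2-[4-(benzyloxy)-3-methoxyphenyl]-2,3-dihydro-1-benzofuran-4-yl]prop-2-en-1-one | COc1cc([C@@H]2Oc3c(OCc4ccccc4)ccc(/C=C/C(=O)c4c(O)cc(OCc5ccccc5)cc4OCc4ccccc4)c3[C@H]2COCc2ccccc2)ccc1OCc1ccccc1 | intermediate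
23 | 5,7-bis(benzyloxy)-2-[(2R,3S)-7-(benzyloxy)-3-[(benzyloxy)methyl]-2-[4-(benzyloxy)-3-methoxyphenyl]-2,3-dihydro-1-benzofuran-4-yl]-4H-chromen-4-one | COc1cc([C@@H]2Oc3c(OCc4ccccc4)ccc(-c4cc(=O)c5c(OCc6ccccc6)cc(OCc6ccccc6)cc5o4)c3[C@H]2COCc2ccccc2)ccc1OCc1ccccc1 | intermediate
24 | 2,3-epoxide of 23 (2,3-epoxy-2,3-dihydrochromen-4-one, epoxide configuration not defined) | COc1cc([C@@H]2Oc3c(OCc4ccccc4)ccc(C45OC4C(=O)c4c(OCc6ccccc6)cc(OCc6ccccc6)cc4O5)c3[C@H]2COCc2ccccc2)ccc1OCc1ccccc1 | intermediate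
25 | 5,7-bis(benzyloxy)-2-[(2R,3S)-7-(benzyloxy)-3-[(benzyloxy)methyl]-2-[4-(benzyloxy)-3-methoxyphenyl]-2,3-dihydro-1-benzofuran-4-yl]-3-hydroxy-4H-chromen-4-one | COc1cc([C@@H]2Oc3c(OCc4ccccc4)ccc(-c4oc5cc(OCc6ccccc6)cc(OCc6ccccc6)c5c(=O)c4O)c3[C@H]2COCc2ccccc2)ccc1OCc1ccccc1 | intermediate
26 | 3,5,7-trihydroxy-2-[(2R,3S)-7-hydroxy-2-(4-hydroxy-3-methoxyphenyl)-3-(hydroxymethyl)-2,3-dihydro-1-benzofuran-4-yl]-4H-chromen-4-one | COc1cc([C@@H]2Oc3c(O)ccc(-c4oc5cc(O)cc(O)c5c(=O)c4O)c3[C@H]2CO)ccc1O | target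

**Totals**

Total step count: 17. Longest linear sequence: 12 steps (steps 1–6, 11, 12, 14–17).

**Steps most likely to fail**

Step 11. Two processes may defeat it: insufficient face selectivity at the ylide carbon (low enantiomeric purity), or diversion of the phenoxide by O-alkylation with the electron-rich benzylsulfonium salt. The fallback replaces reagent control by resolution and sets out from 7 and 12. Bromide 12 is S-alkylated onto achiral thiolane (AgBF4, CH2Cl2) to give 1-[4-(benzyloxy)-3-methoxybenzyl]thiolan-1-ium tetrafluoroborate F1. Its ylide is annulated with 7 under the same carbonate conditions to give racemic trans-7-(benzyloxy)-3-[(benzyloxy)methyl]-2-[4-(benzyloxy)-3-methoxyphenyl]-4-bromo-2,3-dihydro-1-benzofuran F2. Preparative chromatography on a chiral polysaccharide phase then separates 17, where the route is rejoined, from the (2S,3R) enantiomer F3.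

Step 6. The β-alkoxy benzylic cation may ionise slowly and, once formed, lose a proton towards the enol ether and cyclise to a benzofuran faster than sulfinate captures it. The fallback uses a fluoride-triggered methide precursor made without acid and sets out from 6. The phenol is silylated (TBSCl, imidazole, DMF) to 1-[3-(benzyloxy)-6-bromo-2-{[tert-butyl(dimethyl)silyl]oxy}phenyl]-2-(benzyloxy)ethan-1-ol F4. The benzylic alcohol is acetylated (Ac2O, pyridine, DMAP) to 1-[3-(benzyloxy)-6-bromo-2-{[tert-butyl(dimethyl)silyl]oxy}phenyl]-2-(benzyloxy)ethyl acetate F5. F5 is then treated with CsF and Cs2CO3 in MeCN in the presence of 13: desilylation gives the phenoxide, which expels acetate to the same methide 14, and the annulation returns to the route at 17.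

Step 16. Epoxidation of the hindered, electron-poor chromone double bond may be slow, so that excess DMDO begins to oxidise benzylic C–H bonds of the benzyl ethers or C2–H. The fallback uses C3 metalation instead of epoxidation and sets out from 23. LDA in THF at −78 °C should give the 3-lithioflavone F6, B(OMe)3 traps it as the dimethyl flavon-3-ylboronate F7, and H2O2/AcOH oxidises the C–B bond in the same flask to give 25, where the route is rejoined.

**Further compounds**

F1 | step 11 | 1-[4-(benzyloxy)-3-methoxybenzyl]thiolan-1-ium tetrafluoroborate | COc1cc(C[S+]2CCCC2)ccc1OCc1ccccc1.F[B-](F)(F)F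
F2 | step 11 | racemic trans-7-(benzyloxy)-3-[(benzyloxy)methyl]-2-[4-(benzyloxy)-3-methoxyphenyl]-4-bromo-2,3-dihydro-1-benzofuran (both enantiomers) | COc1cc([C@@H]2Oc3c(OCc4ccccc4)ccc(Br)c3[C@H]2COCc2ccccc2)ccc1OCc1ccccc1.COc1cc([C@H]2Oc3c(OCc4ccccc4)ccc(Br)c3[C@@H]2COCc2ccccc2)ccc1OCc1ccccc1
F3 | step 11 | (2S,3R)-7-(benzyloxy)-3-[(benzyloxy)methyl]-2-[4-(benzyloxy)-3-methoxyphenyl]-4-bromo-2,3-dihydro-1-benzofuran | COc1cc([C@H]2Oc3c(OCc4ccccc4)ccc(Br)c3[C@@H]2COCc2ccccc2)ccc1OCc1ccccc1
F4 | step 6 | 1-[3-(benzyloxy)-6-bromo-2-{[tert-butyl(dimethyl)silyl]oxy}phenyl]-2-(benzyloxy)ethan-1-ol (racemic) | OC(COCc1ccccc1)c1c(Br)ccc(OCc2ccccc2)c1O[Si](C)(C)C(C)(C)C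
F5 | step 6 | 1-[3-(benzyloxy)-6-bromo-2-{[tert-butyl(dimethyl)silyl]oxy}phenyl]-2-(benzyloxy)ethyl acetate (racemic) | CC(=O)OC(COCc1ccccc1)c1c(Br)ccc(OCc2ccccc2)c1O[Si](C)(C)C(C)(C)C
F6 | step 16 | [5,7-bis(benzyloxy)-2-[(2R,3S)-7-(benzyloxy)-3-[(benzyloxy)methyl]-2-[4-(benzyloxy)-3-methoxyphenyl]-2,3-dihydro-1-benzofuran-4-yl]-4-oxo-4H-chromen-3-yl]lithium | COc1cc([C@@H]2Oc3c(OCc4ccccc4)ccc(-c4oc5cc(OCc6ccccc6)cc(OCc6ccccc6)c5c(=O)c4[Li])c3[C@H]2COCc2ccccc2)ccc1OCc1ccccc1
F7 | step 16 | dimethyl [5,7-bis(benzyloxy)-2-[(2R,3S)-7-(benzyloxy)-3-[(benzyloxy)methyl]-2-[4-(benzyloxy)-3-methoxyphenyl]-2,3-dihydro-1-benzofuran-4-yl]-4-oxo-4H-chromen-3-yl]boronate | COc1cc([C@@H]2Oc3c(OCc4ccccc4)ccc(-c4oc5cc(OCc6ccccc6)cc(OCc6ccccc6)c5c(=O)c4B(OC)OC)c3[C@H]2COCc2ccccc2)ccc1OCc1ccccc1
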